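**Retrosynthetic overview**

1. The acid comes from its methyl ester. The C6 quaternary centre is disconnected last: a catalyst-controlled dearomative C-prenylation of an aromatic 5,7-dihydroxychromanone, and before it a reductive alkylation of C6–H with a cyclobutane aldehyde.
2. The pyranone ring (O1, C2, C3, C4) is closed by a Kabbe condensation on an o-hydroxyacetophenone.
3. The carbocycle (C4a, C5, C6, C7, C8, C8a) is not made as a six-membered ring. It grows from the four-membered ring of a cyclobutenone (C8a = carbonyl carbon, C6 = vinyl CH, C7 = C–OBn, C8 = CH bearing the side chain) by insertion of the two carbons of a siloxyalkyne (C4a, C5) into the C8a–C6 bond.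
4. Enabling feature: the carbocycle carries oxygen on C5, C7 and C8a, with carbon substituents in between. C8a(O)–C8–C7(O)–C6 is therefore a 3-alkoxycyclobutenone (ketene + ynol ether), and C4a(acyl)–C5(O) is a siloxyalkyne, so all six ring atoms are differentiated before the ring exists.
5. Ring order: cyclobutane (step 3) and cyclobutenone (step 9), then benzene ring (step 10), then pyranone (step 12). Stereocentres: side chain by anhydride desymmetrisation, cyclobutane by Rh 1,4-addition plus epimerisation, C6 by the Pd catalyst.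

Key step: step 10

Remark: the enolised β-triketone of the target is drawn as its 5-hydroxy-4,7-dione tautomer and all tautomers are treated as one compound; the sense of induction stated for the chiral catalysts in steps 1 and 8 is the expected one, and the antipodal catalyst is taken if it proves opposite.

**Route**

Step 1
Reactants: 1 4,4-dimethylcyclopent-2-en-1-one
Product: 2 (R)-3,3-dimethyl-4-(prop-1-en-2-yl)cyclopentan-1-one
Conditions: [Rh(cod)Cl]2 (2.5 mol %), (R)-BINAP, isopropenyl-Bpin, KOH (cat.), dioxane/H2O, 80 °C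
Reagents that add atoms: isopropenylboronic acid pinacol ester, CC(=C)B1OC(C)(C)C(C)(C)O1
Why: Hayashi–Miyaura asymmetric 1,4-addition; the alkenyl–Rh(BINAP) species adds to one enone face and sets C4 (R), the only catalyst-set centre of the cyclobutane unit.

Step 2
Reactants: 2 ketone
Product: 4 (R)-2-diazo-4,4-dimethyl-3-(prop-1-en-2-yl)cyclopentan-1-one, via trifluoroacetyl ketone 3 (not isolated)
Conditions: LiHMDS, THF, −78 °C; CF3CO2CH2CF3; work-up; then MsN3, Et3N, H2O, MeCN, rt
Reagents that add atoms: methanesulfonyl azide, CS(=O)(=O)N=[N+]=[N-]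
Why: Regitz-type detrifluoroacetylative diazo transfer; kinetic deprotonation should occur at C5 (next to the tertiary CH) and not at C2 (next to the quaternary CMe2), which places the diazo group beside the isopropenyl-bearing carbon, whose configuration is not touched.

Step 3
Reactants: 4 diazoketone
Product: 7 methyl (1R,2R)-3,3-dimethyl-2-(prop-1-en-2-yl)cyclobutane-1-carboxylate, via ketene 5 (not isolated), via cis-ester 6 (not isolated)
Conditions: hν (Hg lamp, Pyrex), MeOH, 0–25 °C; then NaOMe (cat.), MeOH, 50 °C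
Reagents that add atoms: methanol, CO
Why: photochemical Wolff rearrangement (ring contraction of a 2-diazocyclopentanone) with MeOH trapping of the ketene; NaOMe then equilibrates the new ester-bearing centre to the more stable trans arrangement (1R), controlled by the fixed (2R) centre.

Step 4
Reactants: 7 trans ester
Product: 8 (1R,2R)-3,3-dimethyl-2-(prop-1-en-2-yl)cyclobutane-1-carbaldehyde
Conditions: DIBAL-H (1.05 equiv), CH2Cl2, −78 °C; aq. Rochelle salt
Reagents that add atoms: none
Why: partial ester reduction through the aluminium hemiacetal, stable at −78 °C; the trans aldehyde is also the thermodynamic epimer.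

Step 5
Reactants: 9 but-3-yn-2-one
Product: 10 2-ethynyl-2-methyl-1,3-dioxolane
Conditions: (TMSOCH2)2, TMSOTf (cat.), CH2Cl2, −78 °C
Reagents that add atoms: 1,2-bis(trimethylsilyloxy)ethane, C[Si](C)(C)OCCO[Si](C)(C)C
Why: TMSOTf-catalysed ketalisation with the bis-silyl ether at low temperature, which avoids conjugate addition to the ynone.

Step 6
Reactants: 10 alkyne
Product: 12 triisopropyl{[(2-methyl-1,3-dioxolan-2-yl)ethynyl]oxy}silane, via lithium ynolate 11 (not isolated)
Conditions: n-BuLi, THF, −78 °C; LiOOt-Bu (from t-BuOOH + LiHMDS), −78 → 0 °C; TIPSOTf, −78 °C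
Reagents that add atoms: tert-butyl hydroperoxide, CC(C)(C)OO; triisopropylsilyl triflate, CC(C)[Si](C(C)C)(C(C)C)OS(=O)(=O)C(F)(F)F
Why: oxidation of the metallated alkyne by lithium tert-butyl peroxide gives the ynolate, which the bulky silyl triflate traps on oxygen (siloxyalkyne synthesis from terminal alkynes).

Step 7
Reactants: 13 benzyl alcohol
Product: 15 [(ethynyloxy)methyl]benzene (benzyl ethynyl ether), via dichlorovinyl ether 14 (not isolated)
Conditions: KH, THF, 0 °C; Cl2C=CHCl, rt; then n-BuLi (2.4 equiv), −78 → −40 °C; MeOH, −78 °C; used cold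
Reagents that add atoms: trichloroethylene, ClC=C(Cl)Cl
Why: ynol ether synthesis from trichloroethylene; alkoxide addition gives the (E)-dichlorovinyl ether, and n-BuLi then effects elimination and chlorine–lithium exchange before cold protonation.

Step 8
Reactants: 16 3-propylglutaric anhydride
Product: 17 (S)-3-(2-methoxy-2-oxoethyl)hexanoic acid
Conditions: (DHQD)2AQN (10 mol %), MeOH (10 equiv), Et2O, −20 °C
Reagents that add atoms: methanol, CO
Why: cinchona-alkaloid-catalysed desymmetrising methanolysis of a prochiral cyclic anhydride; the catalyst selects one enantiotopic carbonyl and sets C3 (S), the later benzylic centre.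

Step 9
Reactants: 17 hemiester; 15 benzyl ethynyl ether
Product: 20 methyl (3R)-3-[(1RS)-2-(benzyloxy)-4-oxocyclobut-2-en-1-yl]hexanoate, via acid chloride 18 (not isolated), via ketene 19 (not isolated)
Conditions: (COCl)2, DMF (cat.), CH2Cl2, 0 °C → rt; concentrate; then 15, Et3N, Et2O, 0 °C → rt
Reagents that add atoms: none
Why: dehydrohalogenation to the aldoketene and regioselective ketene–ynol ether [2+2] cycloaddition (alkyne carbon β to oxygen bonds to the ketene carbonyl carbon); the side-chain centre is β to the ketene and not enolisable, and the new ring centre is erased in step 10.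

Step 10
Reactants: 20 cyclobutenone; 12 siloxyalkyne
Product: 25 methyl (R)-3-[6-(benzyloxy)-2-hydroxy-3-(2-methyl-1,3-dioxolan-2-yl)-4-(triisopropylsilyloxy)phenyl]hexanoate, via vinylketene 21 (not isolated), via 4-alkenylcyclobutenone 22 (not isolated), via dienylketene 23 (not isolated), via cyclohexadienone 24 (not isolated)
Conditions: 12 (1.5 equiv), PhMe, 80 → 110 °C, sealed tube
Reagents that add atoms: none
Why: Heating opens 20 by 4π conrotatory ring opening to vinylketene 21, which adds 12 in a [2+2] cycloaddition to give 22; this four-membered ring opens again to dienylketene 23, which closes to 24 and tautomerises to the phenol, so the two alkyne carbons end up inserted into the C(=O)–CH= bond of the original ring (ring expansion by two atoms). The closest known reaction type is the Danheiser benzannulation of cyclobutenones with siloxyalkynes. The transient four-membered ring closes by a thermal ketene–alkyne [2+2] cycloaddition and the six-membered carbocycle by a thermally allowed disrotatory 6π electrocyclisation that forms the C8a–C8 bond. No new stereocentre persists: the ring centres of 20, 22 and 24 are erased on aromatisation, and the side-chain centre (R) lies outside the pericyclic array and is not enolisable. The step needs regioselectivity in the [2+2] (secured by the polarisation of the siloxyalkyne, whose carbon β to oxygen bonds to the ketene carbonyl carbon, so that OH, masked acetyl and OTIPS end up contiguous), outward rotation of the side chain in the ring opening (so that H is inside and 6π closure follows) and chemoselectivity against acylation of the product phenol by the ketene (secured by excess alkyne).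

Step 11
Reactants: 25 phenol ketal
Product: 26 methyl (R)-3-[3-acetyl-6-(benzyloxy)-2-hydroxy-4-(triisopropylsilyloxy)phenyl]hexanoate
Conditions: PPTS (cat.), acetone/H2O, 40 °C
Reagents that add atoms: water, O
Why: acid-catalysed hydrolysis of the benzylic dioxolane through a stabilised oxocarbenium ion; the aryl silyl ether, benzyl ether and methyl ester should survive these mild conditions.

Step 12
Reactants: 26 o-hydroxyacetophenone
Product: 27 methyl (R)-3-[7-(benzyloxy)-2,2-dimethyl-4-oxo-5-(triisopropylsilyloxy)chroman-8-yl]hexanoate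
Conditions: acetone (excess), pyrrolidine, MeOH, 25 → 50 °C
Reagents that add atoms: acetone, CC(C)=O
Why: Kabbe condensation (amine-mediated aldol condensation with acetone, then 6-endo oxa-Michael closure); only the 2-OH is free, which fixes the position of the pyranone ring.

Step 13
Reactants: 27 chromanone
Product: 28 methyl (R)-3-[7-(benzyloxy)-5-hydroxy-2,2-dimethyl-4-oxochroman-8-yl]hexanoate
Conditions: TBAF, AcOH (1.1 equiv each), THF, 0 °C
Reagents that add atoms: none
Why: fluoride cleavage of the aryl silyl ether under buffered conditions; the benzyl ether still masks the 7-OH, so no phenoxide sits next to the ester.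

Step 14
Reactants: 28 benzyl ether
Product: 29 methyl (R)-3-(5,7-dihydroxy-2,2-dimethyl-4-oxochroman-8-yl)hexanoate
Conditions: H2 (1 atm), 10 % Pd/C, EtOAc, rt
Reagents that add atoms: none
Why: hydrogenolysis of the benzyl ether; no alkene is present at this stage and the aryl ketone should not be reduced at 1 atm.

Step 15
Reactants: 29 dihydroxychromanone; 8 cyclobutane aldehyde
Product: 31 methyl (R)-3-[6-{[(1S,2R)-3,3-dimethyl-2-(prop-1-en-2-yl)cyclobutyl]methyl}-5,7-dihydroxy-2,2-dimethyl-4-oxochroman-8-yl]hexanoate, via ortho-quinone methide 30 (not isolated)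
Conditions: Hantzsch ester (1.2 equiv), L-proline (20 mol %), CH2Cl2/EtOH, 25 °C
Reagents that add atoms: none
Why: organocatalytic three-component reductive alkylation (Knoevenagel-type condensation to the ortho-quinone methide, then hydride transfer from the Hantzsch ester) at C6, the only free ring position; the aldehyde α-centre stays under thermodynamic trans control and the β-centre is untouched.

Step 16
Reactants: 31 C6-alkylated dihydroxychromanone
Product: 32 methyl (R)-3-[(6R)-6-{[(1S,2R)-3,3-dimethyl-2-(prop-1-en-2-yl)cyclobutyl]methyl}-5-hydroxy-2,2-dimethyl-6-(3-methylbut-2-en-1-yl)-4,7-dioxo-3,4,6,7-tetrahydro-2H-chromen-8-yl]hexanoate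
Conditions: Pd2(dba)3·CHCl3 (2.5 mol %), N,N'-(trans-cyclohexane-1,2-diyl)bis[2-(diphenylphosphino)benzamide] (7.5 mol %, enantiomer chosen for the 6R configuration), tert-butyl prenyl carbonate (1.2 equiv), CH2Cl2, 0 → 25 °C
Reagents that add atoms: tert-butyl (3-methylbut-2-en-1-yl) carbonate, CC(C)=CCOC(=O)OC(C)(C)C
Why: Proposed new method: Pd(0) ionises the carbonate to a cationic (η3-prenyl)Pd–bisphosphine complex and tert-butoxide, which deprotonates the acidic 7-OH; the phenoxide attacks the unsubstituted allyl terminus through C6 in an outer-sphere step (O-allylation is reversible under Pd(0), and attack through C8 with its secondary alkyl group is more hindered), and the chiral pocket of the ligand selects the face of the planar nucleophile, so C6 (R) is set under catalyst control because the other stereocentres are remote; the closest known reactions are the Tsuji–Trost asymmetric allylic dearomatisation of 2-naphthols with this ligand class and the non-asymmetric Pd-catalysed dearomative C-allylation of acylphloroglucinols.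

Step 17
Reactants: 32 methyl ester
Product: 33 (R)-3-[(6R)-6-{[(1S,2R)-3,3-dimethyl-2-(prop-1-en-2-yl)cyclobutyl]methyl}-5-hydroxy-2,2-dimethyl-6-(3-methylbut-2-en-1-yl)-4,7-dioxo-3,4,6,7-tetrahydro-2H-chromen-8-yl]hexanoic acid
Conditions: LiOH·H2O (3 equiv), THF/H2O, 0 °C → rt; then 1 M HCl to pH 3 at 0 °C
Reagents that add atoms: lithium hydroxide, [Li+].[OH-]
Why: saponification of the methyl ester; the enolised β-triketone is present as its anion and so is shielded from hydroxide, premature lactonisation of the ortho-hydroxy ester in steps 14–16 would be reversed here, and cold, brief acidification should spare the acid-labile alkenes.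

**Compound list**

1 | 4,4-dimethylcyclopent-2-en-1-one | O=C1C=CC(C)(C)C1 | starting material
2 | (R)-3,3-dimethyl-4-(prop-1-en-2-yl)cyclopentan-1-one | C=C(C)[C@H]1CC(=O)CC1(C)C | intermediate
3 | (3R)-4,4-dimethyl-3-(prop-1-en-2-yl)-2-(trifluoroacetyl)cyclopentan-1-one (C2 epimers) | C=C(C)[C@H]1C(C(=O)C(F)(F)F)C(=O)CC1(C)C | intermediate
4 | (R)-2-diazo-4,4-dimethyl-3-(prop-1-en-2-yl)cyclopentan-1-one | C=C(C)[C@H]1C(=[N+]=[N-])C(=O)CC1(C)C | intermediate
5 | [(2R)-3,3-dimethyl-2-(prop-1-en-2-yl)cyclobutylidene]methanone (ketene) | C=C(C)[C@H]1C(=C=O)CC1(C)C | intermediate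
6 | methyl (1S,2R)-3,3-dimethyl-2-(prop-1-en-2-yl)cyclobutane-1-carboxylate (cis) | C=C(C)[C@H]1[C@@H](C(=O)OC)CC1(C)C | intermediate
7 | methyl (1R,2R)-3,3-dimethyl-2-(prop-1-en-2-yl)cyclobutane-1-carboxylate (trans) | C=C(C)[C@H]1[C@H](C(=O)OC)CC1(C)C | intermediate
8 | (1R,2R)-3,3-dimethyl-2-(prop-1-en-2-yl)cyclobutane-1-carbaldehyde | C=C(C)[C@H]1[C@H](C=O)CC1(C)C | intermediate
9 | but-3-yn-2-one | CC(=O)C#C | starting material
10 | 2-ethynyl-2-methyl-1,3-dioxolane | CC1(C#C)OCCO1 | intermediate
11 | lithium (2-methyl-1,3-dioxolan-2-yl)ethynolate | [Li+].[O-]C#CC1(C)OCCO1 | intermediate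
12 | triisopropyl{[(2-methyl-1,3-dioxolan-2-yl)ethynyl]oxy}silane | CC1(C#CO[Si](C(C)C)(C(C)C)C(C)C)OCCO1 | intermediate
13 | benzyl alcohol | OCc1ccccc1 | starting material
14 | (E)-{[(1,2-dichloroethenyl)oxy]methyl}benzene | Cl/C=C(/Cl)OCc1ccccc1 | intermediate
15 | [(ethynyloxy)methyl]benzene | C#COCc1ccccc1 | intermediate
16 | 3-propylglutaric anhydride (4-propyloxane-2,6-dione) | CCCC1CC(=O)OC(=O)C1 | starting material
17 | (S)-3-(2-methoxy-2-oxoethyl)hexanoic acid | OC(=O)C[C@H](CCC)CC(=O)OC | intermediate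
18 | methyl (R)-3-(2-chloro-2-oxoethyl)hexanoate | ClC(=O)C[C@H](CCC)CC(=O)OC | intermediate
19 | methyl (R)-3-(2-oxoethenyl)hexanoate (ketene) | O=C=C[C@H](CCC)CC(=O)OC | intermediate
20 | methyl (3R)-3-[(1RS)-2-(benzyloxy)-4-oxocyclobut-2-en-1-yl]hexanoate | O=C1C=C(OCc2ccccc2)C1[C@H](CCC)CC(=O)OC | intermediate
21 | methyl (3R,4Z)-5-(benzyloxy)-7-oxo-3-propylhepta-4,6-dienoate (vinylketene) | O=C=C/C(OCc1ccccc1)=C/[C@H](CCC)CC(=O)OC | intermediate
22 | methyl (3R,4Z)-5-(benzyloxy)-5-[3-(2-methyl-1,3-dioxolan-2-yl)-4-oxo-2-(triisopropylsilyloxy)cyclobut-2-en-1-yl]-3-propylpent-4-enoate (ring sp3 carbon as a mixture) | O=C1C(C2(C)OCCO2)=C(O[Si](C(C)C)(C(C)C)C(C)C)C1/C(OCc1ccccc1)=C/[C@H](CCC)CC(=O)OC | intermediate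
23 | methyl (3R,4Z,6E)-5-(benzyloxy)-8-(2-methyl-1,3-dioxolan-2-yl)-9-oxo-3-propyl-7-(triisopropylsilyloxy)nona-4,6,8-trienoate (dienylketene) | O=C=C(C1(C)OCCO1)/C(O[Si](C(C)C)(C(C)C)C(C)C)=C\C(OCc1ccccc1)=C\[C@H](CCC)CC(=O)OC | intermediate
24 | methyl (3R)-3-[2-(benzyloxy)-5-(2-methyl-1,3-dioxolan-2-yl)-6-oxo-4-(triisopropylsilyloxy)cyclohexa-2,4-dien-1-yl]hexanoate (ring sp3 carbon as a mixture) | O=C1C(C2(C)OCCO2)=C(O[Si](C(C)C)(C(C)C)C(C)C)C=C(OCc2ccccc2)C1[C@H](CCC)CC(=O)OC | intermediate
25 | methyl (R)-3-[6-(benzyloxy)-2-hydroxy-3-(2-methyl-1,3-dioxolan-2-yl)-4-(triisopropylsilyloxy)phenyl]hexanoate | Oc1c(C2(C)OCCO2)c(O[Si](C(C)C)(C(C)C)C(C)C)cc(OCc2ccccc2)c1[C@H](CCC)CC(=O)OC | intermediate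
26 | methyl (R)-3-[3-acetyl-6-(benzyloxy)-2-hydroxy-4-(triisopropylsilyloxy)phenyl]hexanoate | CC(=O)c1c(O)c([C@H](CCC)CC(=O)OC)c(OCc2ccccc2)cc1O[Si](C(C)C)(C(C)C)C(C)C | intermediate
27 | methyl (R)-3-[7-(benzyloxy)-2,2-dimethyl-4-oxo-5-(triisopropylsilyloxy)chroman-8-yl]hexanoate | CC1(C)CC(=O)c2c(O[Si](C(C)C)(C(C)C)C(C)C)cc(OCc3ccccc3)c([C@H](CCC)CC(=O)OC)c2O1 | intermediate
28 | methyl (R)-3-[7-(benzyloxy)-5-hydroxy-2,2-dimethyl-4-oxochroman-8-yl]hexanoate | CC1(C)CC(=O)c2c(O)cc(OCc3ccccc3)c([C@H](CCC)CC(=O)OC)c2O1 | intermediate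
29 | methyl (R)-3-(5,7-dihydroxy-2,2-dimethyl-4-oxochroman-8-yl)hexanoate | CC1(C)CC(=O)c2c(O)cc(O)c([C@H](CCC)CC(=O)OC)c2O1 | intermediate
30 | methyl (R)-3-[6-{[(1S,2R)-3,3-dimethyl-2-(prop-1-en-2-yl)cyclobutyl]methylidene}-5-hydroxy-2,2-dimethyl-4,7-dioxo-3,4,6,7-tetrahydro-2H-chromen-8-yl]hexanoate (ortho-quinone methide) | C=C(C)[C@H]1[C@H](C=C2C(=O)C([C@H](CCC)CC(=O)OC)=C3OC(C)(C)CC(=O)C3=C2O)CC1(C)C | intermediate
31 | methyl (R)-3-[6-{[(1S,2R)-3,3-dimethyl-2-(prop-1-en-2-yl)cyclobutyl]methyl}-5,7-dihydroxy-2,2-dimethyl-4-oxochroman-8-yl]hexanoate | C=C(C)[C@H]1[C@H](Cc2c(O)c3c(c([C@H](CCC)CC(=O)OC)c2O)OC(C)(C)CC3=O)CC1(C)C | intermediate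
32 | methyl (R)-3-[(6R)-6-{[(1S,2R)-3,3-dimethyl-2-(prop-1-en-2-yl)cyclobutyl]methyl}-5-hydroxy-2,2-dimethyl-6-(3-methylbut-2-en-1-yl)-4,7-dioxo-3,4,6,7-tetrahydro-2H-chromen-8-yl]hexanoate | C=C(C)[C@H]1[C@H](C[C@]2(CC=C(C)C)C(=O)C([C@H](CCC)CC(=O)OC)=C3OC(C)(C)CC(=O)C3=C2O)CC1(C)C | intermediate
33 | (R)-3-[(6R)-6-{[(1S,2R)-3,3-dimethyl-2-(prop-1-en-2-yl)cyclobutyl]methyl}-5-hydroxy-2,2-dimethyl-6-(3-methylbut-2-en-1-yl)-4,7-dioxo-3,4,6,7-tetrahydro-2H-chromen-8-yl]hexanoic acid | C=C(C)[C@H]1[C@H](C[C@]2(CC=C(C)C)C(=O)C([C@H](CCC)CC(=O)O)=C3OC(C)(C)CC(=O)C3=C2O)CC1(C)C | target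

**Totals**

Total step count: 17. Longest linear sequence: 10 steps (16 → 33, steps 8–17).

**Steps most likely to fail**

Step 16 (Proposed new method). The risk is poor facial discrimination, because the nucleophile is flanked by two similar oxygenated carbons, and competing allylation through C8 or oxygen. The fallback sets out from 31 and comes back at 32. 31 is C-prenylated without a chiral catalyst (LiHMDS, prenyl bromide, THF, −78 → 0 °C, the classical gem-dialkylation of C-alkylated acylphloroglucinols). This should give 32 together with its C6 epimer, methyl (R)-3-[(6S)-6-{[(1S,2R)-3,3-dimethyl-2-(prop-1-en-2-yl)cyclobutyl]methyl}-5-hydroxy-2,2-dimethyl-6-(3-methylbut-2-en-1-yl)-4,7-dioxo-3,4,6,7-tetrahydro-2H-chromen-8-yl]hexanoate F1. The two are diastereomers, so they are separated by preparative HPLC and 32 is carried on.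

Step 10. The risk is slow capture of the vinylketene by the hindered, inductively deactivated ketal-bearing alkyne, so that ketene dimerisation, acylation of the product phenol or premature lactonisation takes over. The fallback sets out from 20 and comes back at 26 and uses a less hindered alkyne. Commercial 3,3-diethoxyprop-1-yne is converted as in step 6 through lithium 3,3-diethoxyprop-1-yn-1-olate F2 into triisopropyl[(3,3-diethoxyprop-1-yn-1-yl)oxy]silane F3. Heating F3 with 20 should pass through 21, the 4-alkenylcyclobutenone F4, the dienylketene F5 and the cyclohexadienone F6 to the phenol acetal F7. Dilute acid gives the salicylaldehyde F8. MeTi(OiPr)3 adds to the aldehyde only and gives the carbinol F9, and MnO2 oxidises it to 26.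

Step 15. The risk is tautomerisation of the ortho-quinone methide to the alkenylphenol, with loss of the cyclobutane α-centre, or sluggish condensation of the α-branched aldehyde with the acyl-deactivated ring. The fallback sets out from 29 and 8 and comes back at 31, replacing the polar alkylation by a cross-coupling. 29 is brominated at C6 (NBS, MeCN, 0 °C) to the bromide F10 and acetylated (Ac2O, pyridine, DMAP) to the diacetate F11. 8 is reduced (NaBH4, MeOH) to the alcohol F12, converted (I2, PPh3, imidazole) into the iodide F13 and this (Zn dust, LiCl, THF) into the alkylzinc iodide F14. Negishi coupling of F11 with F14 (Pd(OAc)2, CPhos, THF) gives the coupled diacetate F15, and K2CO3 in MeOH removes the acetates to give 31.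

**Further compounds**

F1 | step 16 | methyl (R)-3-[(6S)-6-{[(1S,2R)-3,3-dimethyl-2-(prop-1-en-2-yl)cyclobutyl]methyl}-5-hydroxy-2,2-dimethyl-6-(3-methylbut-2-en-1-yl)-4,7-dioxo-3,4,6,7-tetrahydro-2H-chromen-8-yl]hexanoate | C=C(C)[C@H]1[C@H](C[C@@]2(CC=C(C)C)C(=O)C([C@H](CCC)CC(=O)OC)=C3OC(C)(C)CC(=O)C3=C2O)CC1(C)C
F2 | step 10 | lithium 3,3-diethoxyprop-1-yn-1-olate | [Li+].[O-]C#CC(OCC)OCC
F3 | step 10 | triisopropyl[(3,3-diethoxyprop-1-yn-1-yl)oxy]silane | CCOC(OCC)C#CO[Si](C(C)C)(C(C)C)C(C)C
F4 | step 10 | methyl (3R,4Z)-5-(benzyloxy)-5-[3-(diethoxymethyl)-4-oxo-2-(triisopropylsilyloxy)cyclobut-2-en-1-yl]-3-propylpent-4-enoate | O=C1C(C(OCC)OCC)=C(O[Si](C(C)C)(C(C)C)C(C)C)C1/C(OCc1ccccc1)=C/[C@H](CCC)CC(=O)OC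
F5 | step 10 | methyl (3R,4Z,6E)-5-(benzyloxy)-8-(diethoxymethyl)-9-oxo-3-propyl-7-(triisopropylsilyloxy)nona-4,6,8-trienoate | O=C=C(C(OCC)OCC)/C(O[Si](C(C)C)(C(C)C)C(C)C)=C\C(OCc1ccccc1)=C\[C@H](CCC)CC(=O)OC
F6 | step 10 | methyl (3R)-3-[2-(benzyloxy)-5-(diethoxymethyl)-6-oxo-4-(triisopropylsilyloxy)cyclohexa-2,4-dien-1-yl]hexanoate | O=C1C(C(OCC)OCC)=C(O[Si](C(C)C)(C(C)C)C(C)C)C=C(OCc2ccccc2)C1[C@H](CCC)CC(=O)OC
F7 | step 10 | methyl (R)-3-[6-(benzyloxy)-3-(diethoxymethyl)-2-hydroxy-4-(triisopropylsilyloxy)phenyl]hexanoate | CCOC(OCC)c1c(O)c([C@H](CCC)CC(=O)OC)c(OCc2ccccc2)cc1O[Si](C(C)C)(C(C)C)C(C)C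
F8 | step 10 | methyl (R)-3-[6-(benzyloxy)-3-formyl-2-hydroxy-4-(triisopropylsilyloxy)phenyl]hexanoate | O=Cc1c(O)c([C@H](CCC)CC(=O)OC)c(OCc2ccccc2)cc1O[Si](C(C)C)(C(C)C)C(C)C
F9 | step 10 | methyl (3R)-3-[6-(benzyloxy)-2-hydroxy-3-(1-hydroxyethyl)-4-(triisopropylsilyloxy)phenyl]hexanoate | CC(O)c1c(O)c([C@H](CCC)CC(=O)OC)c(OCc2ccccc2)cc1O[Si](C(C)C)(C(C)C)C(C)C
F10 | step 15 | methyl (R)-3-(6-bromo-5,7-dihydroxy-2,2-dimethyl-4-oxochroman-8-yl)hexanoate | CC1(C)CC(=O)c2c(O)c(Br)c(O)c([C@H](CCC)CC(=O)OC)c2O1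
F11 | step 15 | methyl (R)-3-(5,7-diacetoxy-6-bromo-2,2-dimethyl-4-oxochroman-8-yl)hexanoate | CC1(C)CC(=O)c2c(OC(C)=O)c(Br)c(OC(C)=O)c([C@H](CCC)CC(=O)OC)c2O1
F12 | step 15 | [(1R,2R)-3,3-dimethyl-2-(prop-1-en-2-yl)cyclobutyl]methanol | C=C(C)[C@H]1[C@H](CO)CC1(C)C
F13 | step 15 | (1R,2R)-1-(iodomethyl)-3,3-dimethyl-2-(prop-1-en-2-yl)cyclobutane | C=C(C)[C@H]1[C@H](CI)CC1(C)C
F14 | step 15 | {[(1R,2R)-3,3-dimethyl-2-(prop-1-en-2-yl)cyclobutyl]methyl}zinc iodide | C=C(C)[C@H]1[C@H](C[Zn]I)CC1(C)C
F15 | step 15 | methyl (R)-3-[5,7-diacetoxy-6-{[(1S,2R)-3,3-dimethyl-2-(prop-1-en-2-yl)cyclobutyl]methyl}-2,2-dimethyl-4-oxochroman-8-yl]hexanoate | C=C(C)[C@H]1[C@H](Cc2c(OC(C)=O)c3c(c([C@H](CCC)CC(=O)OC)c2OC(C)=O)OC(C)(C)CC3=O)CC1(C)C
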